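**Plan**

- Retrosynthesis (ring A = benzo ring, ring B = 4‑hydroxyphenyl, ring C = pyran ring): the C4–aryl bond to the acylphloroglucinol ring is cut first (Friedel–Crafts on a C4 cation), the C4 carbinol is taken back to a flavanone, and ring C of the flavanone is cut at O1–C8a, C4–C4a and O1–C2.
- Enabling feature: ring A carries the ether oxygen O1 and the benzylic carbon C4 on the neighbouring carbons C8a and C4a. This ortho O/C pair is what an aryne (C4a≡C8a) leaves when it inserts into the O–C(=O) bond of a cinnamic acid.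
- The C7 oxygen is too far from the triple bond to steer the addition, so a chlorine is placed on C5, next to C4a, as a temporary regiocontrol group; it leaves in the last step together with the benzyl groups.
- Forward order: aryne precursor from 4‑(benzyloxy)phenol (steps 1–3); aryne/cinnamic acid annulation closes ring C as a racemic flavanone (step 4); dynamic kinetic transfer hydrogenation (step 5); acylphloroglucinol (step 6); C4 arylation (step 7); hydrogenolysis (step 8).
- Stereochemistry: C2 (S) comes from catalyst control in step 5, where the flavanone racemizes by ring opening and closure; C4 comes from substrate‑controlled attack trans to the C2 aryl group in step 7.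

Key step: step 4

Remark: compounds 1, 7, 12 and 13 are taken as purchasable.
Remark: in the chlorinated compounds 15, F7 and F8 the C4 descriptor is S, in the target it is R, for the same spatial arrangement, because chlorine on C5 raises the CIP rank of C4a above that of the trihydroxyphenyl carbon.

**Step 1**
Reactants: 1 4‑(benzyloxy)phenol
Product: 2 4‑(benzyloxy)‑2‑chlorophenol
Conditions: SO2Cl2 (1.05 equiv), CH2Cl2, 0 °C to rt, dark
Reagents that add atoms: sulfuryl chloride, ClS(Cl)(=O)=O
Why: Electrophilic aromatic chlorination should go ortho to the free hydroxyl group, the strongest donor, since its para position is blocked.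

**Step 2**
Reactants: 2 4‑(benzyloxy)‑2‑chlorophenol
Product: 3 4‑(benzyloxy)‑2‑bromo‑6‑chlorophenol
Conditions: NBS (1.05 equiv), i‑Pr2NH (10 mol %), CH2Cl2, 0 °C
Reagents that add atoms: N‑bromosuccinimide, O=C1CCC(=O)N1Br
Why: Amine‑mediated ortho bromination of a phenol should take the only free position ortho to the hydroxyl group.

**Step 3**
Reactants: 3 4‑(benzyloxy)‑2‑bromo‑6‑chlorophenol
Product: 6 4‑(benzyloxy)‑2‑chloro‑6‑(trimethylsilyl)phenyl trifluoromethanesulfonate, via aryl trimethylsilyl ether 4 (not isolated), via lithium 2‑silylphenoxide 5 (not isolated)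
Conditions: HMDS, THF, 65 °C, then evaporation; n‑BuLi (1.1 equiv), THF, −78 °C; Tf2O (1.2 equiv), −78 °C to rt
Reagents that add atoms: hexamethyldisilazane, C[Si](C)(C)N[Si](C)(C)C; trifluoromethanesulfonic anhydride, O=S(=O)(OS(=O)(=O)C(F)(F)F)C(F)(F)F
Why: O‑silylation, bromine–lithium exchange (chlorine is inert at −78 °C), retro‑Brook 1,3 O‑to‑C silyl shift and triflation of the phenoxide form the standard sequence to ortho‑silylaryl triflates.

**Step 4**
Reactants: 6 4‑(benzyloxy)‑2‑chloro‑6‑(trimethylsilyl)phenyl trifluoromethanesulfonate; 7 (E)‑3‑[4‑(benzyloxy)phenyl]prop‑2‑enoic acid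
Product: 10 racemic 7‑(benzyloxy)‑2‑[4‑(benzyloxy)phenyl]‑5‑chloro‑2,3‑dihydro‑4H‑chromen‑4‑one, via 5‑(benzyloxy)‑3‑chlorobenzyne 8 (not isolated), via cesium chalcone phenoxide 9 (not isolated)
Conditions: 6 (1.5 equiv), CsF (4 equiv), THF, 125 °C, sealed tube; then NaOAc, EtOH, 78 °C on the crude product to complete ring closure
Reagents that add atoms: none
Why: Fluoride‑induced desilylation of 6 with loss of triflate gives aryne 8, and the cesium carboxylate of 7 adds through oxygen to C8a, the aryne carbon remote from chlorine, because the C5–Cl bond next to the triple bond flattens and polarizes the aryne so that attack at C8a places the carbanion on C4a beside the electron‑withdrawing chlorine (the benzyloxy group on C7 is one position further away and opposes this only weakly). The C4a carbanion then attacks the ester carbonyl through a four‑membered transition structure (anionic Fries‑type 1,3 O‑to‑C acyl shift), so that the O1–C8a and C4–C4a bonds are made in one operation and phenoxide 9 results. Ring C is closed by 6‑endo‑trig oxa‑Michael addition of this phenoxide to the enone, favoured here because the ortho chlorine twists the chalcone carbonyl out of conjugation with ring A. The closest known reaction type is the fluoride‑induced insertion of arynes into the O–C(=O) bond of α,β‑unsaturated carboxylic acids with tandem oxa‑Michael closure to 4‑chromanones. C2 is formed without control and 10 is racemic, which is intended, since step 5 resolves it dynamically through the same ring‑opening equilibrium. The step needs regioselectivity, secured by the chlorine, and acyl transfer in preference to protonation or conjugate addition of the carbanion, secured by the aprotic medium, excess CsF, the high temperature and the s‑trans ester geometry that holds the β‑carbon away from C4a.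

**Step 5**
Reactants: 10 racemic 7‑(benzyloxy)‑2‑[4‑(benzyloxy)phenyl]‑5‑chloro‑2,3‑dihydro‑4H‑chromen‑4‑one
Product: 11 (2S,4S)‑7‑(benzyloxy)‑2‑[4‑(benzyloxy)phenyl]‑5‑chloro‑3,4‑dihydro‑2H‑chromen‑4‑ol (2,4‑cis)
Conditions: RuCl[(S,S)‑TsDPEN](p‑cymene) (2 mol %), HCO2H/DBU (1:1.2), MeCN, 40 °C
Reagents that add atoms: none
Why: Noyori asymmetric transfer hydrogenation under dynamic kinetic resolution should work because the amine base racemizes C2 by retro‑oxa‑Michael/oxa‑Michael equilibration while the (S,S) catalyst delivers hydride to the Re face of the aryl ketone (4S, as for acetophenone) and does so fast only for the (2S) enantiomer, where hydride enters anti to the C2 aryl group, so that C2 (S) and C4 (S) are both set by the catalyst.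

**Step 6**
Reactants: 12 benzene‑1,3,5‑triol (phloroglucinol); 13 dodecanoyl chloride
Product: 14 1‑(2,4,6‑trihydroxyphenyl)dodecan‑1‑one
Conditions: AlCl3 (4 equiv), PhNO2/CH2Cl2, 0 °C to 60 °C; aqueous HCl work‑up
Reagents that add atoms: none
Why: Friedel–Crafts C‑acylation of phloroglucinol should stop at the monoketone because the first acyl group deactivates the ring.

**Step 7**
Reactants: 11 (2S,4S)‑7‑(benzyloxy)‑2‑[4‑(benzyloxy)phenyl]‑5‑chloro‑3,4‑dihydro‑2H‑chromen‑4‑ol; 14 1‑(2,4,6‑trihydroxyphenyl)dodecan‑1‑one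
Product: 15 1‑{3‑[(2S,4S)‑7‑(benzyloxy)‑2‑[4‑(benzyloxy)phenyl]‑5‑chloro‑3,4‑dihydro‑2H‑chromen‑4‑yl]‑2,4,6‑trihydroxyphenyl}dodecan‑1‑one (2,4‑trans)
Conditions: 14 (3 equiv), BF3·OEt2 (0.3 equiv), 1,4‑dioxane, 15 °C
Reagents that add atoms: none
Why: Friedel–Crafts alkylation should work because acid ionizes the C4 carbinol to a benzylic cation stabilized by O1 (ortho) and the C7 benzyloxy group (para), and one of the two equivalent free ring positions of 14 attacks it on the face opposite the pseudo‑equatorial C2 aryl group (axial attack on the half‑chair), which sets C4 trans to C2 under substrate control and, the addition being reversible, also gives the more stable isomer with the C4 aryl group pseudo‑axial and clear of the C5 substituent.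

**Step 8**
Reactants: 15 1‑{3‑[(2S,4S)‑7‑(benzyloxy)‑2‑[4‑(benzyloxy)phenyl]‑5‑chloro‑3,4‑dihydro‑2H‑chromen‑4‑yl]‑2,4,6‑trihydroxyphenyl}dodecan‑1‑one
Product: 16 (+)‑myristinin A, 1‑{2,4,6‑trihydroxy‑3‑[(2S,4R)‑7‑hydroxy‑2‑(4‑hydroxyphenyl)‑3,4‑dihydro‑2H‑chromen‑4‑yl]phenyl}dodecan‑1‑one
Conditions: H2 (1 atm), Pd(OH)2/C, NaOAc (2 equiv), EtOAc/MeOH, rt
Reagents that add atoms: none
Why: Catalytic hydrogenolysis should cleave both benzyl ethers and the aryl C–Cl bond in one operation while NaOAc takes up the HCl that would otherwise threaten the acid‑labile C4–aryl bond, the hydrogen‑bonded acylphloroglucinol ketone and both stereocenters staying untouched.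

**Compound list**

1 | 4‑(benzyloxy)phenol | Oc1ccc(OCc2ccccc2)cc1 | starting material
2 | 4‑(benzyloxy)‑2‑chlorophenol | Oc1ccc(OCc2ccccc2)cc1Cl | intermediate
3 | 4‑(benzyloxy)‑2‑bromo‑6‑chlorophenol | Oc1c(Br)cc(OCc2ccccc2)cc1Cl | intermediate
4 | [4‑(benzyloxy)‑2‑bromo‑6‑chlorophenoxy]trimethylsilane (not isolated) | C[Si](C)(C)Oc1c(Br)cc(OCc2ccccc2)cc1Cl | intermediate
5 | lithium 4‑(benzyloxy)‑2‑chloro‑6‑(trimethylsilyl)phenoxide (not isolated) | [Li+].[O-]c1c(Cl)cc(OCc2ccccc2)cc1[Si](C)(C)C | intermediate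
6 | 4‑(benzyloxy)‑2‑chloro‑6‑(trimethylsilyl)phenyl trifluoromethanesulfonate | C[Si](C)(C)c1cc(OCc2ccccc2)cc(Cl)c1OS(=O)(=O)C(F)(F)F | intermediate
7 | (E)‑3‑[4‑(benzyloxy)phenyl]prop‑2‑enoic acid | OC(=O)/C=C/c1ccc(OCc2ccccc2)cc1 | starting material
8 | 5‑(benzyloxy)‑3‑chlorobenzyne, 5‑(benzyloxy)‑3‑chloro‑1,2‑didehydrobenzene (not isolated) | ClC1=CC(OCc2ccccc2)=CC#C1 | intermediate
9 | cesium 5‑(benzyloxy)‑3‑chloro‑2‑[(E)‑3‑[4‑(benzyloxy)phenyl]prop‑2‑enoyl]phenolate (not isolated) | [Cs+].[O-]c1cc(OCc2ccccc2)cc(Cl)c1C(=O)/C=C/c1ccc(OCc2ccccc2)cc1 | intermediate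
10 | racemic 7‑(benzyloxy)‑2‑[4‑(benzyloxy)phenyl]‑5‑chloro‑2,3‑dihydro‑4H‑chromen‑4‑one (C2 undefined) | O=C1CC(c2ccc(OCc3ccccc3)cc2)Oc2cc(OCc3ccccc3)cc(Cl)c21 | intermediate
11 | (2S,4S)‑7‑(benzyloxy)‑2‑[4‑(benzyloxy)phenyl]‑5‑chloro‑3,4‑dihydro‑2H‑chromen‑4‑ol (cis) | O[C@H]1C[C@@H](c2ccc(OCc3ccccc3)cc2)Oc2cc(OCc3ccccc3)cc(Cl)c21 | intermediate
12 | benzene‑1,3,5‑triol (phloroglucinol) | Oc1cc(O)cc(O)c1 | starting material
13 | dodecanoyl chloride | CCCCCCCCCCCC(=O)Cl | starting material
14 | 1‑(2,4,6‑trihydroxyphenyl)dodecan‑1‑one | CCCCCCCCCCCC(=O)c1c(O)cc(O)cc1O | intermediate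
15 | 1‑{3‑[(2S,4S)‑7‑(benzyloxy)‑2‑[4‑(benzyloxy)phenyl]‑5‑chloro‑3,4‑dihydro‑2H‑chromen‑4‑yl]‑2,4,6‑trihydroxyphenyl}dodecan‑1‑one (trans) | CCCCCCCCCCCC(=O)c1c(O)cc(O)c([C@@H]2C[C@@H](c3ccc(OCc4ccccc4)cc3)Oc3cc(OCc4ccccc4)cc(Cl)c32)c1O | intermediate
16 | (+)‑myristinin A, 1‑{2,4,6‑trihydroxy‑3‑[(2S,4R)‑7‑hydroxy‑2‑(4‑hydroxyphenyl)‑3,4‑dihydro‑2H‑chromen‑4‑yl]phenyl}dodecan‑1‑one | CCCCCCCCCCCC(=O)c1c(O)cc(O)c([C@@H]2C[C@@H](c3ccc(O)cc3)Oc3cc(O)ccc32)c1O | target

**Step count**

Total: 8 steps. Longest linear sequence: 7 steps (1, 2, 3, 4, 5, 7, 8); step 6 is a one‑step side branch.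

**Steps most likely to fail**

Step 4. The carbanion on C4a may be protonated before acyl transfer (leaving only O‑arylation), may lose chloride, or may add in conjugate fashion, so that the C4–C4a bond is not formed. The fallback sets out from 6 and keeps the same regiochemical logic with a more reliable aryne reaction, then builds the enone classically:
- Treatment of 6 with CsF in DMF at rt, followed by aqueous acid, should give 4‑(benzyloxy)‑2‑chloro‑6‑hydroxybenzaldehyde F1 by insertion of the aryne into the formamide C=O bond and hydrolysis.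
- Addition of MeMgBr (2.2 equiv, THF, 0 °C) should give 5‑(benzyloxy)‑3‑chloro‑2‑(1‑hydroxyethyl)phenol F2.
- Oxidation with MnO2 in CH2Cl2 should give 1‑[4‑(benzyloxy)‑2‑chloro‑6‑hydroxyphenyl]ethan‑1‑one F3.
- Claisen–Schmidt condensation with 4‑(benzyloxy)benzaldehyde (KOH, EtOH) should give (E)‑1‑[4‑(benzyloxy)‑2‑chloro‑6‑hydroxyphenyl]‑3‑[4‑(benzyloxy)phenyl]prop‑2‑en‑1‑one F4.
- F4 should close to the flavanone with NaOAc in ethanol at reflux, which comes back to the route at 10.

Step 5. Racemization of C2 by ring opening and closure may be slower than reduction of the mismatched enantiomer, or the transient chalcone may itself be reduced, which would erode enantiomeric and diastereomeric purity. The fallback sets out from 10 and replaces asymmetric catalysis by enzymatic resolution: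
- Reduction with NaBH4 (MeOH/THF, 0 °C), hydride entering anti to the C2 aryl group, should give racemic cis‑7‑(benzyloxy)‑2‑[4‑(benzyloxy)phenyl]‑5‑chloro‑3,4‑dihydro‑2H‑chromen‑4‑ol F5.
- Lipase‑catalysed acylation (Candida rugosa lipase, vinyl acetate, t‑BuOMe, 35 °C) should, by the usual preference of lipases for the (R)‑carbinol of aryl alkyl carbinols, convert the (2R,4R) enantiomer into (2R,4R)‑7‑(benzyloxy)‑2‑[4‑(benzyloxy)phenyl]‑5‑chloro‑3,4‑dihydro‑2H‑chromen‑4‑yl acetate F6.
- The unreacted (2S,4S) alcohol is separated by chromatography, which comes back to the route at 11. F6 can be recycled by methanolysis and oxidation to 10.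

Step 7. The acylated phloroglucinol may be too weak a nucleophile, so that the cation eliminates to the flav‑3‑ene and oligomerizes, O‑alkylation or twofold alkylation competes, or facial selectivity and the C2 centre erode through prolonged exposure to acid. The fallback sets out from 11 and moves the acylation behind the C–C bond formation:
- Reaction of 11 with excess phloroglucinol 12 (5 equiv, BF3·OEt2, dioxane, rt), a far better nucleophile, should give 2‑[(2S,4S)‑7‑(benzyloxy)‑2‑[4‑(benzyloxy)phenyl]‑5‑chloro‑3,4‑dihydro‑2H‑chromen‑4‑yl]benzene‑1,3,5‑triol F7 with the same trans selectivity.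
- Houben–Hoesch acylation with dodecanenitrile (ZnCl2, HCl gas, Et2O, 0 °C) at one of the two equivalent free positions should give the ketiminium chloride of 15 F8.
- Hydrolysis of F8 in warm water comes back to the route at 15.

**Further compounds**

F1 | step 4 | 4‑(benzyloxy)‑2‑chloro‑6‑hydroxybenzaldehyde | O=Cc1c(O)cc(OCc2ccccc2)cc1Cl
F2 | step 4 | 5‑(benzyloxy)‑3‑chloro‑2‑(1‑hydroxyethyl)phenol (racemic) | CC(O)c1c(O)cc(OCc2ccccc2)cc1Cl
F3 | step 4 | 1‑[4‑(benzyloxy)‑2‑chloro‑6‑hydroxyphenyl]ethan‑1‑one | CC(=O)c1c(O)cc(OCc2ccccc2)cc1Cl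
F4 | step 4 | (E)‑1‑[4‑(benzyloxy)‑2‑chloro‑6‑hydroxyphenyl]‑3‑[4‑(benzyloxy)phenyl]prop‑2‑en‑1‑one | Oc1cc(OCc2ccccc2)cc(Cl)c1C(=O)/C=C/c1ccc(OCc2ccccc2)cc1
F5 | step 5 | racemic cis‑7‑(benzyloxy)‑2‑[4‑(benzyloxy)phenyl]‑5‑chloro‑3,4‑dihydro‑2H‑chromen‑4‑ol (both enantiomers written) | O[C@H]1C[C@@H](c2ccc(OCc3ccccc3)cc2)Oc2cc(OCc3ccccc3)cc(Cl)c21.O[C@@H]1C[C@H](c2ccc(OCc3ccccc3)cc2)Oc2cc(OCc3ccccc3)cc(Cl)c21
F6 | step 5 | (2R,4R)‑7‑(benzyloxy)‑2‑[4‑(benzyloxy)phenyl]‑5‑chloro‑3,4‑dihydro‑2H‑chromen‑4‑yl acetate | CC(=O)O[C@@H]1C[C@H](c2ccc(OCc3ccccc3)cc2)Oc2cc(OCc3ccccc3)cc(Cl)c21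
F7 | step 7 | 2‑[(2S,4S)‑7‑(benzyloxy)‑2‑[4‑(benzyloxy)phenyl]‑5‑chloro‑3,4‑dihydro‑2H‑chromen‑4‑yl]benzene‑1,3,5‑triol | Oc1cc(O)c([C@@H]2C[C@@H](c3ccc(OCc4ccccc4)cc3)Oc3cc(OCc4ccccc4)cc(Cl)c32)c(O)c1
F8 | step 7 | 1‑{3‑[(2S,4S)‑7‑(benzyloxy)‑2‑[4‑(benzyloxy)phenyl]‑5‑chloro‑3,4‑dihydro‑2H‑chromen‑4‑yl]‑2,4,6‑trihydroxyphenyl}dodecan‑1‑iminium chloride | CCCCCCCCCCCC(=[NH2+])c1c(O)cc(O)c([C@@H]2C[C@@H](c3ccc(OCc4ccccc4)cc3)Oc3cc(OCc4ccccc4)cc(Cl)c32)c1O.[Cl-]
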